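Start from the pace.

| flask | substrate | solid reagent | remark | time |
|---|---|---|---|---|
| beta | 0.023 M | 0.029 M | run made earlier |  |
| eta | 0.023 M | 0.12 M | run made earlier |  |
| epsilon | 0.011 M | 0.0575 M | run made earlier |  |
| flask | 0.023 M | 0.0575 M |  | 40 h |

| run | time / h | target / % | isomer of the product / % | substrate / % |
|---|---|---|---|---|
| beta | 6.00 | 1.3 | 0.5 | 97.5 |
| beta | 15.0 | 6.6 | 2.3 | 91.8 |
| beta | 20.0 | 9.4 | 2.6 | 88.5 |
| beta | 30.0 | 13.3 | 4.0 | 82.5 |
| beta | 40.0 | 16.9 | 7.3 | 76.8 |
| beta | 50.0 | 18.0 | 10.0 | 72.2 |
| eta | 4.00 | 1.6 | 1.3 | 98.4 |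
| eta | 6.00 | 1.5 | 0 | 97.7 |
| eta | 8.00 | 3.1 | 1.3 | 96.0 |
| eta | 15.0 | 7.9 | 0.9 | 90.6 |
| eta | 20.0 | 9.7 | 1.7 | 87.9 |
| eta | 30.0 | 13.6 | 4.1 | 82.0 |
| eta | 50.0 | 17.3 | 9.1 | 72.7 |
| epsilon | 10.0 | 5.2 | 1.1 | 93.0 |
| epsilon | 20.0 | 11.7 | 3.0 | 84.8 |
| epsilon | 30.0 | 17.2 | 5.0 | 76.8 |
| epsilon | 40.0 | 20.1 | 8.5 | 71.2 |
| epsilon | 50.0 | 21.8 | 11.9 | 65.9 |

(standard deviation of a reading: 0.5 percentage points)

- at the start none of the solid reagent is in solution
- a reading or a percentage of target counts all its forms, free or not
- the concentration of target that is asked is that of its free form alone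

* concentration of target (only what is free in solution) at 40 h, in M
* concentration of isomer of the product at 40 h, in M
* concentration of substrate at 40 h, in M

Climb the ladder of times upward. First comes the lag. Up to 6.00 h, the beta run loses substrate at a pace that needs 240 h for the whole charge. From there to 40.0 h, that time reads 164 h, which is shorter. Next stands the asked 40 h, shorter than the whole-charge time, so at that pace expect this flask to have lost 24.4 % of its substrate. Last comes the solid. At one reagent per substrate lost, the same pace needs 411 h for this flask's charge.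

Now compare charges. Beta and eta read 82.5 % and 82.0 % substrate at 30.0 h, despite 0.029 M against 0.12 M of solid. Treat the loss as zero order in the solid charge. Epsilon, with 0.011 M of substrate, reads 76.8 % at 30.0 h.

Define the loss number: substrate charged per substrate lost at 40 h, the reciprocal of the fraction lost. Beta reads 4.31, and epsilon reads 3.47. Assume a straight line in c(substrate) through these two readings. Its slope is 69.8 /M.

This flask has beta's substrate charge, so my reckoning gives c(substrate) = 0.0177 M. Beta's readings also give c(isomer of the product) = 0.00168 M and c(target) = 0.00389 M, which I take as free.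

The forecast gives c(target) = 0.0032 M (range 0.0021 M to 0.0039 M), c(isomer of the product) = 0.0016 M and c(substrate) = 0.0177 M. It differs from me on target: “I assume a modest bound share”.

The flask gives c(target) = 0.00375 M, c(isomer of the product) = 0.00158 M and c(substrate) = 0.0177 M.

    substrate + partner ⇌ isomer of the product (K = 1600 /M, k = 0.820 /M/h)
    solid reagent ⇌ partner, rate k2*(cs2 - [partner]) while solid is left; crystals form when [partner] > cs2 (solubility = 9.40 mM, k = 0.0340 /h)
    crystals ⇌ target, rate k3*(cs3 - [target]) while solid is left; crystals form when [target] > cs3 (solubility = 14.0 mM, k = 5.60 /h)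
    substrate + partner ⇌ target (K = 59.0 /M, k = 6.60 /M/h)

Free target in the flask stands above the forecast by a factor of 1.17, with crystals at 0 % at 40.0 h. The flask's loss number is 4.31, beside beta's 4.31. Take the neighbour with 0.057 M of substrate, its solid charge and time unchanged. The line gives it a loss number of 6.69, so expect 85.1 % of its substrate left. The neighbour keeps 85 %.

The runs are simulated with constants of no real substance, and the scatter is random.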